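**Plan**

- Retrosynthesis: the four benzyl ethers are removed last. Ring A is cut at C4a–C5 and C8–C8a (5-sulfinyl-dihydropyranone plus a 1,1,3-trioxygenated diene). Ring C is cut at C2–C3 and O1–C8a (aryl aldehyde plus a 1-methoxy-3-silyloxybutadiene). The biaryl bond C3'–C8'' is cut by a Suzuki–Miyaura disconnection.
- Enabling feature: ring C is a 2-aryl-2,3-dihydropyran-4-one fused to ring A only through C4a–C8a. O1, C2, C3 and C4 with the C2 stereocentre therefore map onto an aldehyde C=O plus the diene, and the remaining C4a=C8a enone bond is the handle for ring A.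
- Forward order: apigenin supplies the flavone half intact; then the biaryl bond, ring C by hetero-Diels–Alder reaction, ring A by Diels–Alder reaction and aromatisation, and hydrogenolysis.
- Stereochemistry: the only stereocentre, C2 (S), is set by the (S)-BINOL/Ti(OiPr)4 catalyst in the addition to the aldehyde. No later step breaks C2–O1 or exposes the ring to base.

Key step: step 6

Assumption: (S)-BINOL is taken to deliver the 2S product, the same carbonyl face as in the BINOL/Ti(OiPr)4 additions to benzaldehyde. If a check on the first batch showed the opposite sense, (R)-BINOL would be used and nothing else changes.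

Shorthand in names: Ar = 4-(benzyloxy)-3-{5,7-bis(benzyloxy)-2-[4-(benzyloxy)phenyl]-4-oxo-4H-chromen-8-yl}phenyl. Unprimed locants are the flavanone (dihydropyranone) unit, single primes its aryl ring, double primes the flavone unit.

**Route**

Step 1
Reactants: 1 apigenin
Product: 2 5,7-bis(benzyloxy)-2-[4-(benzyloxy)phenyl]-4H-chromen-4-one
Conditions: BnBr (excess), K2CO3, DMF, 80 °C
Reagents that add atoms: benzyl bromide, BrCc1ccccc1
Why: Williamson etherification; carbonate in hot DMF with excess benzyl bromide should also alkylate the hydrogen-bonded 5-OH.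

Step 2
Reactants: 2 tri-O-benzylapigenin
Product: 3 5,7-bis(benzyloxy)-2-[4-(benzyloxy)phenyl]-8-iodo-4H-chromen-4-one
Conditions: N-iodosuccinimide, CF3CO2H (cat.), CH2Cl2–CH3CN, 0 °C to rt, dark
Reagents that add atoms: N-iodosuccinimide, O=C1CCC(=O)N1I
Why: Electrophilic aromatic iodination; in 5,7-di-O-alkylated flavones C8 is the position that halogenates, as known for this substrate class.

Step 3
Reactants: 4 3-bromo-4-hydroxybenzaldehyde
Product: 5 4-(benzyloxy)-3-bromobenzaldehyde
Conditions: BnBr, K2CO3, DMF, rt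
Reagents that add atoms: benzyl bromide, BrCc1ccccc1
Why: Williamson etherification of an acidic para-formyl phenol.

Step 4
Reactants: 5 4-(benzyloxy)-3-bromobenzaldehyde
Product: 6 4-(benzyloxy)-3-(4,4,5,5-tetramethyl-1,3,2-dioxaborolan-2-yl)benzaldehyde
Conditions: bis(pinacolato)diboron, PdCl2(dppf), KOAc, 1,4-dioxane, 85 °C
Reagents that add atoms: bis(pinacolato)diboron, CC1(C)OB(OC1(C)C)B1OC(C)(C)C(C)(C)O1
Why: Miyaura borylation of an electron-poor aryl bromide; the weak acetate base leaves the aldehyde untouched.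

Step 5
Reactants: 3 the 8-iodoflavone; 6 the aryl pinacol boronate
Product: 7 4-(benzyloxy)-3-{5,7-bis(benzyloxy)-2-[4-(benzyloxy)phenyl]-4-oxo-4H-chromen-8-yl}benzaldehyde (Ar–CHO)
Conditions: Pd(OAc)2, SPhos, K3PO4, toluene–H2O, 90 °C
Reagents that add atoms: none
Why: Suzuki–Miyaura coupling; the bulky electron-rich biaryl phosphine should carry the hindered C8''–I bond through oxidative addition and reductive elimination to the tri-ortho-substituted biaryl.

Step 6
Reactants: 7 Ar–CHO; 8 (E)-1-methoxy-3-(trimethylsilyloxy)buta-1,3-diene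
Product: 10 (2S)-2-Ar-2,3-dihydro-4H-pyran-4-one, via silylated aldol adduct 9 (not isolated)
Conditions: (S)-BINOL (40 mol %), Ti(OiPr)4 (20 mol %), CF3CO2H (cat.), 4 Å MS, toluene–Et2O, −20 °C; then CF3CO2H, CH2Cl2, 0 °C
Reagents that add atoms: none
Why: The BINOL titanium Lewis acid binds the formyl oxygen of 7, and the CH2 terminus of diene 8 attacks the carbonyl carbon in the Mukaiyama-aldol manifold of the formal hetero-Diels–Alder reaction, forming C2–C3 and giving silyl ether 9. Trifluoroacetic acid then removes the silyl group, and the carbinol oxygen adds to the methoxy-bearing enone carbon with loss of methanol, forming O1–C8a. The closest known reaction type is the BINOL/Ti(OiPr)4-catalysed hetero-Diels–Alder reaction of aryl aldehydes with 1-methoxy-3-silyloxybutadienes to 2-aryl-2,3-dihydro-4H-pyran-4-ones. Ring C closes as a six-membered ring, overall in a [4+2] sense and stepwise by 6-endo-trig oxa-conjugate addition followed by β-elimination. The C2 stereocentre is controlled by the chiral titanium complex, which leaves one face of the bound aldehyde open, (S)-BINOL being chosen for 2S. The step needs facial selectivity and reaction at the formyl group only; the aldehyde is the single unhindered aldehyde with the flavone meta and remote, the vinylogous-ester carbonyl C4''=O is inert to the diene, and the raised catalyst loading offsets its binding of titanium.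

Step 7
Reactants: 10 (2S)-2-Ar-2,3-dihydro-4H-pyran-4-one
Product: 12 (2S)-2-Ar-5-(phenylsulfanyl)-2,3-dihydro-4H-pyran-4-one, via chloro sulfide adduct 11 (not isolated)
Conditions: PhSCl (1.05 equiv), CH2Cl2, −78 °C; then Et3N, −78 to 0 °C
Reagents that add atoms: benzenesulfenyl chloride, ClSc1ccccc1
Why: Electrophilic sulfenylation of the enol-ether carbon C5 by anti addition of the sulfenyl chloride and base-induced loss of HCl, the reaction type used for 2-thio glycals; the non-aromatic, C6-unsubstituted enol ether is the most nucleophilic π bond present and C2 is not involved.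

Step 8
Reactants: 12 the 5-phenylsulfanyl dihydropyranone
Product: 13 (2S)-2-Ar-5-(phenylsulfinyl)-2,3-dihydro-4H-pyran-4-one (mixture of epimers at sulfur)
Conditions: mCPBA (1.0 equiv), CH2Cl2, −78 to −40 °C
Reagents that add atoms: 3-chloroperoxybenzoic acid, OOC(=O)c1cccc(Cl)c1
Why: Chemoselective sulfide-to-sulfoxide oxidation with one equivalent of peracid at low temperature; the electron-poor enone and the aryl ethers are inert, and the sulfur stereocentre is lost in step 10.

Step 9
Reactants: 14 methyl (E)-3-methoxybut-2-enoate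
Product: 15 1,3-dimethoxy-1-(trimethylsilyloxy)buta-1,3-diene (geometry at the ketene acetal not controlled)
Conditions: LiN(iPr)2, THF, −78 °C; Me3SiCl, −78 °C to rt; distillation
Reagents that add atoms: chlorotrimethylsilane, C[Si](C)(C)Cl
Why: γ-Deprotonation of the vinylogous ester and O-silylation of the dienolate, the standard silyl ketene acetal formation.

Step 10
Reactants: 13 the 5-phenylsulfinyl dihydropyranone; 15 the trioxygenated diene
Product: 18 (2S)-2-Ar-5-hydroxy-7-methoxy-2,3-dihydro-4H-chromen-4-one, via sulfinyl cycloadduct 16 (not isolated), via aryl silyl ether 17 (not isolated)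
Conditions: 15 (3 equiv), toluene, rt to 80 °C; then 1 M HCl, THF, 0 °C
Reagents that add atoms: none
Why: Proposed new method: the C4 carbonyl and the sulfinyl group together polarise the C4a=C8a bond of 13 so that C8a is the electrophilic end; the nucleophilic CH2 terminus of ketene-acetal diene 15 should bond to C8a and the acetal carbon to C4a in a [4+2] cycloaddition (or by Mukaiyama–Michael addition and ring closure, which converge on 16); syn-elimination of benzenesulfenic acid across C4a–C8a (sulfinyl group and C8a–H are cis in the adduct) and loss of methanol then aromatise ring A with the silyloxy group at C5 and the methoxy group at C7; the closest known reaction type is the Diels–Alder reaction of 2-sulfinyl enones and sulfinyl quinones with oxygenated silyloxydienes followed by spontaneous sulfoxide elimination to the arene, the regiochemistry following that of the same diene with 2-haloquinones; C2 is a spectator under these neutral conditions.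

Step 11
Reactants: 18 the tetra-O-benzyl flavanone–flavone
Product: 19 CNP0107492.1, (2S)-5-hydroxy-2-{4-hydroxy-3-[5,7-dihydroxy-2-(4-hydroxyphenyl)-4-oxo-4H-chromen-8-yl]phenyl}-7-methoxy-2,3-dihydro-4H-chromen-4-one
Conditions: H2 (1 atm), Pd/C, THF–MeOH, rt, stopped at complete debenzylation
Reagents that add atoms: none
Why: Hydrogenolysis of aryl benzyl ethers over Pd/C under neutral conditions should outpace both saturation of the flavone C2''=C3'' bond and cleavage of the cyclic C2–O1 ether, and without base C2 is not epimerised.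

**Compound list**

1 | apigenin, 5,7-dihydroxy-2-(4-hydroxyphenyl)-4H-chromen-4-one | O=c1cc(-c2ccc(O)cc2)oc2cc(O)cc(O)c12 | starting material
2 | 5,7-bis(benzyloxy)-2-[4-(benzyloxy)phenyl]-4H-chromen-4-one | O=c1cc(-c2ccc(OCc3ccccc3)cc2)oc2cc(OCc3ccccc3)cc(OCc3ccccc3)c12 | intermediate
3 | 5,7-bis(benzyloxy)-2-[4-(benzyloxy)phenyl]-8-iodo-4H-chromen-4-one | Ic1c(OCc2ccccc2)cc(OCc2ccccc2)c2c(=O)cc(-c3ccc(OCc4ccccc4)cc3)oc12 | intermediate
4 | 3-bromo-4-hydroxybenzaldehyde | O=Cc1ccc(O)c(Br)c1 | starting material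
5 | 4-(benzyloxy)-3-bromobenzaldehyde | O=Cc1ccc(OCc2ccccc2)c(Br)c1 | intermediate
6 | 4-(benzyloxy)-3-(4,4,5,5-tetramethyl-1,3,2-dioxaborolan-2-yl)benzaldehyde | O=Cc1ccc(OCc2ccccc2)c(B2OC(C)(C)C(C)(C)O2)c1 | intermediate
7 | Ar–CHO, 4-(benzyloxy)-3-{5,7-bis(benzyloxy)-2-[4-(benzyloxy)phenyl]-4-oxo-4H-chromen-8-yl}benzaldehyde | O=Cc1ccc(OCc2ccccc2)c(-c2c(OCc3ccccc3)cc(OCc3ccccc3)c3c(=O)cc(-c4ccc(OCc5ccccc5)cc4)oc23)c1 | intermediate
8 | (E)-1-methoxy-3-(trimethylsilyloxy)buta-1,3-diene | CO/C=C/C(=C)O[Si](C)(C)C | starting material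
9 | (1E,5S)-5-Ar-1-methoxy-5-(trimethylsilyloxy)pent-1-en-3-one | CO/C=C/C(=O)C[C@H](O[Si](C)(C)C)c1ccc(OCc2ccccc2)c(-c2c(OCc3ccccc3)cc(OCc3ccccc3)c3c(=O)cc(-c4ccc(OCc5ccccc5)cc4)oc23)c1 | intermediate (not isolated)
10 | (2S)-2-Ar-2,3-dihydro-4H-pyran-4-one | O=C1C=CO[C@H](c2ccc(OCc3ccccc3)c(-c3c(OCc4ccccc4)cc(OCc4ccccc4)c4c(=O)cc(-c5ccc(OCc6ccccc6)cc5)oc34)c2)C1 | intermediate
11 | (2S)-2-Ar-6-chloro-5-(phenylsulfanyl)tetrahydro-4H-pyran-4-one, Cl and SPh trans, C5/C6 otherwise undefined | O=C1C(Sc2ccccc2)C(Cl)O[C@H](c2ccc(OCc3ccccc3)c(-c3c(OCc4ccccc4)cc(OCc4ccccc4)c4c(=O)cc(-c5ccc(OCc6ccccc6)cc5)oc34)c2)C1 | intermediate (not isolated)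
12 | (2S)-2-Ar-5-(phenylsulfanyl)-2,3-dihydro-4H-pyran-4-one | O=C1C(Sc2ccccc2)=CO[C@H](c2ccc(OCc3ccccc3)c(-c3c(OCc4ccccc4)cc(OCc4ccccc4)c4c(=O)cc(-c5ccc(OCc6ccccc6)cc5)oc34)c2)C1 | intermediate
13 | (2S)-2-Ar-5-(phenylsulfinyl)-2,3-dihydro-4H-pyran-4-one, epimers at sulfur | O=C1C(S(=O)c2ccccc2)=CO[C@H](c2ccc(OCc3ccccc3)c(-c3c(OCc4ccccc4)cc(OCc4ccccc4)c4c(=O)cc(-c5ccc(OCc6ccccc6)cc5)oc34)c2)C1 | intermediate
14 | methyl (E)-3-methoxybut-2-enoate | CO/C(C)=C/C(=O)OC | starting material
15 | 1,3-dimethoxy-1-(trimethylsilyloxy)buta-1,3-diene | C=C(OC)C=C(OC)O[Si](C)(C)C | intermediate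
16 | (2S)-2-Ar-5,7-dimethoxy-4a-(phenylsulfinyl)-5-(trimethylsilyloxy)-2,3,4a,5,8,8a-hexahydro-4H-chromen-4-one, cis ring fusion, other new centres undefined | O=C1C[C@@H](c2ccc(OCc3ccccc3)c(-c3c(OCc4ccccc4)cc(OCc4ccccc4)c4c(=O)cc(-c5ccc(OCc6ccccc6)cc5)oc34)c2)OC2CC(OC)=CC(OC)(O[Si](C)(C)C)C12S(=O)c1ccccc1 | intermediate (not isolated)
17 | (2S)-2-Ar-7-methoxy-5-(trimethylsilyloxy)-2,3-dihydro-4H-chromen-4-one | COc1cc(O[Si](C)(C)C)c2c(c1)O[C@H](c1ccc(OCc3ccccc3)c(-c3c(OCc4ccccc4)cc(OCc4ccccc4)c4c(=O)cc(-c5ccc(OCc6ccccc6)cc5)oc34)c1)CC2=O | intermediate (not isolated)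
18 | (2S)-2-Ar-5-hydroxy-7-methoxy-2,3-dihydro-4H-chromen-4-one | COc1cc(O)c2c(c1)O[C@H](c1ccc(OCc3ccccc3)c(-c3c(OCc4ccccc4)cc(OCc4ccccc4)c4c(=O)cc(-c5ccc(OCc6ccccc6)cc5)oc34)c1)CC2=O | intermediate
19 | CNP0107492.1, (2S)-5-hydroxy-2-{4-hydroxy-3-[5,7-dihydroxy-2-(4-hydroxyphenyl)-4-oxo-4H-chromen-8-yl]phenyl}-7-methoxy-2,3-dihydro-4H-chromen-4-one | COc1cc(O)c2c(c1)O[C@H](c1ccc(O)c(-c3c(O)cc(O)c4c(=O)cc(-c5ccc(O)cc5)oc34)c1)CC2=O | target

**Step count and risks**

Total: 11 steps. Longest linear sequence: 8 steps (1, 2, 5, 6, 7, 8, 10, 11 from apigenin).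

Steps most likely to fail:

1. Step 10 (proposed new method). The diene may add to C8a only as a conjugate nucleophile and stall before ring closure, or the ring oxygen may be expelled from C8a after that addition so that ring C opens. The fallback uses known chemistry, sets out from aldehyde 7 and comes back at target 19. Commercial 2',6'-dihydroxy-4'-methoxyacetophenone is mono-benzylated (BnBr, K2CO3, acetone) to 1-[2-(benzyloxy)-6-hydroxy-4-methoxyphenyl]ethanone F1. Claisen–Schmidt condensation of F1 with 7 (KOH, EtOH–THF, rt) would give the (E)-chalcone F2. Oxa-Michael ring closure (NaOAc, EtOH, reflux) would give the racemic 5-O-benzyl flavanone F3. Preparative chromatography on a chiral stationary phase would separate the (2S)-enantiomer F4, and hydrogenolysis as in step 11 would give 19. Ring C then comes from chalcone cyclisation, and half of the material is lost in the resolution.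

2. Step 6. The pyrone carbonyl and the ether oxygens may sequester the titanium catalyst, so that the reaction becomes slow and a poorly face-selective background addition takes over. The fallback sets out from 7 and comes back at 10. The boron enolate of (E)-4-chlorobut-3-en-2-one is formed with diisopinocampheylboron chloride (the antipode matched to the S carbinol on a benzaldehyde model) and iPr2NEt in Et2O at −78 °C and added to 7, giving (1E,5S)-5-Ar-1-chloro-5-hydroxypent-1-en-3-one F5. Me3SiOTf and iPr2NEt in CH2Cl2 would then close the ring by oxa-conjugate addition and loss of chloride to give 10. A stoichiometric chiral boron reagent replaces the catalytic Lewis acid.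

3. Step 7. The sulfenyl chloride may also attack the electron-rich flavone positions C6'' and C3'', or sulfenylate twice. The fallback sets out from 10 and comes back at 12. α-Iodination with I2 and pyridine in CH2Cl2, a nucleophile-mediated reaction that flavones do not undergo, would give (2S)-2-Ar-5-iodo-2,3-dihydro-4H-pyran-4-one F6. C–S cross-coupling of F6 with thiophenol (Pd2(dba)3, Xantphos, iPr2NEt, 1,4-dioxane, 90 °C) would then give 12.

**Further compounds**

F1 | step 10 | 1-[2-(benzyloxy)-6-hydroxy-4-methoxyphenyl]ethanone | CC(=O)c1c(O)cc(OC)cc1OCc1ccccc1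
F2 | step 10 | (E)-3-Ar-1-[2-(benzyloxy)-6-hydroxy-4-methoxyphenyl]prop-2-en-1-one | COc1cc(O)c(C(=O)/C=C/c2ccc(OCc3ccccc3)c(-c3c(OCc4ccccc4)cc(OCc4ccccc4)c4c(=O)cc(-c5ccc(OCc6ccccc6)cc5)oc34)c2)c(OCc2ccccc2)c1
F3 | step 10 | racemic 2-Ar-5-(benzyloxy)-7-methoxy-2,3-dihydro-4H-chromen-4-one | COc1cc(OCc2ccccc2)c2c(c1)OC(c1ccc(OCc3ccccc3)c(-c3c(OCc4ccccc4)cc(OCc4ccccc4)c4c(=O)cc(-c5ccc(OCc6ccccc6)cc5)oc34)c1)CC2=O
F4 | step 10 | (2S)-2-Ar-5-(benzyloxy)-7-methoxy-2,3-dihydro-4H-chromen-4-one | COc1cc(OCc2ccccc2)c2c(c1)O[C@H](c1ccc(OCc3ccccc3)c(-c3c(OCc4ccccc4)cc(OCc4ccccc4)c4c(=O)cc(-c5ccc(OCc6ccccc6)cc5)oc34)c1)CC2=O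
F5 | step 6 | (1E,5S)-5-Ar-1-chloro-5-hydroxypent-1-en-3-one | O=C(/C=C/Cl)C[C@H](O)c1ccc(OCc2ccccc2)c(-c2c(OCc3ccccc3)cc(OCc3ccccc3)c3c(=O)cc(-c4ccc(OCc5ccccc5)cc4)oc23)c1
F6 | step 7 | (2S)-2-Ar-5-iodo-2,3-dihydro-4H-pyran-4-one | O=C1C(I)=CO[C@H](c2ccc(OCc3ccccc3)c(-c3c(OCc4ccccc4)cc(OCc4ccccc4)c4c(=O)cc(-c5ccc(OCc6ccccc6)cc5)oc34)c2)C1
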